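**Strategy.** Everything rests on reading the Z-alkylidene γ-lactone together with the neighbouring E-trisubstituted alkene as an opened cyclohex-2-enone: ring C1–C6 map onto the lactone carbonyl carbon, the alkylidene carbon, the exocyclic =CH, the next two CH2 groups and the methyl-bearing alkene carbon. In one operation, base turns a hydroxy mesylate into a hemiketal alkoxide that fragments between C1 and C6 with loss of the C7 mesylate; lactone ring, lactone carbonyl and the new alkene appear together, and the ring alkene becomes the exocyclic Z-alkene. The precursor is a 2,6,6-trisubstituted cyclohexenone with the free carbinol side chain on C2 and, on C6, methyl plus the mesyloxy-bearing chain.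

Key step: step 15

Remark (numbering): the cyclohexenone is numbered C1 (C=O), C2=C3, C4, C5, C6 (quaternary); C7 is the carbinol/mesylate carbon on C6 and C8 the first chain carbon.

Remark (stereochemistry): anti-periplanar fragmentation gives the E alkene only from the (6R,7S) or (6S,7R) pair, in which ring C5 and the C7 oxygen are syn in the zigzag projection. A chair-type aldol of the cyclic dienolate with a chain aldehyde should favour the opposite pair, which would fragment to the Z isomer. The C7–C8 bond is therefore made by chelation-controlled Grignard addition to a C6 formyl group.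

Remark (mixtures): the starting enone is racemic, so ring intermediates are mixtures at C6 relative to the (S)-carbinol. From the Grignard adduct on, the SMILES show the (6R,7S) isomer; the (6S,7R) isomer accompanies it, and both converge because C6 and C7 become sp2 in the key step.

**Route**

Step 1
Reactants: 1 6-methylcyclohex-2-en-1-one
Product: 2 2-iodo-6-methylcyclohex-2-en-1-one
Conditions: I2, K2CO3, DMAP (cat.), THF/H2O, rt
Reagents that add atoms: iodine, II
Why: Amine-catalysed α-iodination of an enone (conjugate addition of the catalyst, iodination of the enolate, elimination) is a standard entry to 2-iodocyclohex-2-enones and leaves the α′ methine untouched.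

Step 2
Reactants: 2 2-iodo-6-methylcyclohex-2-en-1-one; 3 allyltributylstannane
Product: 4 2-allyl-6-methylcyclohex-2-en-1-one
Conditions: Pd2(dba)3 (cat.), AsPh3, CuI, NMP, rt to 50 °C
Reagents that add atoms: none
Why: Stille coupling of an α-iodoenone with an allylstannane under ligand-accelerated, copper-assisted conditions forms the C2–allyl bond without touching the enone.

Step 3
Reactants: 4 2-allyl-6-methylcyclohex-2-en-1-one
Product: 6 2-(5-methyl-6-oxocyclohex-1-en-1-yl)acetaldehyde, via vicinal diol 5 (not isolated)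
Conditions: OsO4 (cat.), NaIO4, 2,6-lutidine, dioxane/H2O, rt
Reagents that add atoms: osmium tetroxide, O=[Os](=O)(=O)=O; sodium periodate, [Na+].[O-]I(=O)(=O)=O
Why: Lemieux–Johnson cleavage dihydroxylates the electron-richer monosubstituted alkene in preference to the conjugated trisubstituted enone alkene, and periodate cleaves the diol to the aldehyde, which is used at once.

Step 4
Reactants: 6 2-(5-methyl-6-oxocyclohex-1-en-1-yl)acetaldehyde; 7 1-bromo-2-methylprop-1-ene
Product: 9 2-[(2S)-2-hydroxy-4-methylpent-3-en-1-yl]-6-methylcyclohex-2-en-1-one, via alkenylchromium dichloride 8 (not isolated)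
Conditions: CrCl2, NiCl2 (cat.), chiral oxazoline–sulfonamide ligand, Et3N, THF, rt
Reagents that add atoms: none
Why: Nozaki–Hiyama–Kishi reaction: the nickel-generated alkenylchromium(III) species is non-basic and adds only to the aldehyde (enone and the acidic CH2 survive), and the chiral sulfonamide-bound chromium directs Re-face addition, which sets the (S)-carbinol.

Step 5
Reactants: 9 2-[(2S)-2-hydroxy-4-methylpent-3-en-1-yl]-6-methylcyclohex-2-en-1-one
Product: 10 6-methyl-2-[(2S)-4-methyl-2-(triethylsilyloxy)pent-3-en-1-yl]cyclohex-2-en-1-one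
Conditions: TESCl, imidazole, DMF, 0 °C
Reagents that add atoms: chlorotriethylsilane, CC[Si](Cl)(CC)CC
Why: Silylation of the secondary allylic alcohol as a triethylsilyl ether, chosen because it can later be removed beside a primary TBDPS ether and a mesylate.

Step 6
Reactants: 10 6-methyl-2-[(2S)-4-methyl-2-(triethylsilyloxy)pent-3-en-1-yl]cyclohex-2-en-1-one
Product: 12 6-(hydroxymethyl)-6-methyl-2-[(2S)-4-methyl-2-(triethylsilyloxy)pent-3-en-1-yl]cyclohex-2-en-1-one, via lithium dienolate 11 (not isolated)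
Conditions: LDA, THF, −78 °C; CH2O (gas), −78 °C; AcOH quench
Reagents that add atoms: formaldehyde, C=O
Why: Kinetic deprotonation of the enone at the α′ methine gives the cross-conjugated dienolate, whose aldol addition to monomeric formaldehyde places the future C7 on C6; the C6 configuration relative to the carbinol is immaterial.

Step 7
Reactants: 12 6-(hydroxymethyl)-6-methyl-2-[(2S)-4-methyl-2-(triethylsilyloxy)pent-3-en-1-yl]cyclohex-2-en-1-one
Product: 13 1-methyl-3-[(2S)-4-methyl-2-(triethylsilyloxy)pent-3-en-1-yl]-2-oxocyclohex-3-ene-1-carbaldehyde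
Conditions: Dess–Martin periodinane, NaHCO3, CH2Cl2, 0 °C to rt
Reagents that add atoms: none
Why: Buffered Dess–Martin oxidation gives the non-enolisable β-keto aldehyde under non-basic conditions, so retro-aldol loss of the one-carbon unit is avoided.

Step 8
Reactants: 14 tert-butyl(but-3-yn-1-yloxy)dimethylsilane
Product: 17 (3E)-6-[(tert-butyldimethylsilyl)oxy]-4-methylhex-3-en-1-ol, via alkenyldimethylalane 15 (not isolated), via lithium alkenylaluminate 16 (not isolated)
Conditions: Me3Al, Cp2ZrCl2 (cat.), CH2Cl2, 0 °C to rt; n-BuLi, hexane/THF, −78 °C; oxirane, −30 °C to rt; aqueous work-up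
Reagents that add atoms: trimethylaluminium, C[Al](C)C; oxirane, C1CO1
Why: Zirconium-catalysed methylalumination of the terminal alkyne (Negishi carboalumination) is syn and puts methyl on the internal carbon, and the derived aluminate opens oxirane with retention, so the E-trisubstituted alkene is fixed here.

Step 9
Reactants: 17 (3E)-6-[(tert-butyldimethylsilyl)oxy]-4-methylhex-3-en-1-ol
Product: 18 (3E)-1-[(tert-butyldimethylsilyl)oxy]-6-[(tert-butyldiphenylsilyl)oxy]-3-methylhex-3-ene
Conditions: TBDPSCl, imidazole, DMF, rt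
Reagents that add atoms: tert-butyl(chloro)diphenylsilane, CC(C)(C)[Si](Cl)(c1ccccc1)c1ccccc1
Why: Standard silylation of the primary alcohol with the robust TBDPS group, which must survive organomagnesium, enolate-free basic and mildly acidic steps.

Step 10
Reactants: 18 (3E)-1-[(tert-butyldimethylsilyl)oxy]-6-[(tert-butyldiphenylsilyl)oxy]-3-methylhex-3-ene
Product: 19 (3E)-6-[(tert-butyldiphenylsilyl)oxy]-3-methylhex-3-en-1-ol
Conditions: PPTS (cat.), MeOH, rt
Reagents that add atoms: none
Why: Acid-catalysed methanolysis cleaves a primary TBS ether far faster than the bulkier TBDPS ether.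

Step 11
Reactants: 19 (3E)-6-[(tert-butyldiphenylsilyl)oxy]-3-methylhex-3-en-1-ol
Product: 20 {[(3E)-6-bromo-4-methylhex-3-en-1-yl]oxy}(tert-butyl)diphenylsilane
Conditions: CBr4, PPh3, CH2Cl2, 0 °C
Reagents that add atoms: tetrabromomethane, BrC(Br)(Br)Br
Why: The Appel reaction converts the primary homoallylic alcohol into the bromide under neutral conditions without risk to the alkene geometry.

Step 12
Reactants: 20 {[(3E)-6-bromo-4-methylhex-3-en-1-yl]oxy}(tert-butyl)diphenylsilane; 13 1-methyl-3-[(2S)-4-methyl-2-(triethylsilyloxy)pent-3-en-1-yl]-2-oxocyclohex-3-ene-1-carbaldehyde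
Product: 22 (6R)-6-[(1S,4E)-7-(tert-butyldiphenylsilyloxy)-1-hydroxy-4-methylhept-4-en-1-yl]-6-methyl-2-[(2S)-4-methyl-2-(triethylsilyloxy)pent-3-en-1-yl]cyclohex-2-en-1-one plus its (6S,1′R) isomer, via alkylmagnesium bromide 21 (not isolated)
Conditions: Mg, Et2O, reflux; then 13, MgBr2·OEt2, CH2Cl2, −78 °C; aq. NH4Cl
Reagents that add atoms: none
Why: Grignard addition to the aldehyde (the hindered enone carbonyl is far less reactive) under chelation control: magnesium bridges the formyl and ring carbonyl oxygens, the C6 methyl then stands axial on the chelate, and the alkyl group should add anti to it, giving the (6R,7S)/(6S,7R) pair required for the E alkene.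

Step 13
Reactants: 22 (6R)-6-[(1S,4E)-7-(tert-butyldiphenylsilyloxy)-1-hydroxy-4-methylhept-4-en-1-yl]-6-methyl-2-[(2S)-4-methyl-2-(triethylsilyloxy)pent-3-en-1-yl]cyclohex-2-en-1-one
Product: 23 (1S,4E)-7-(tert-butyldiphenylsilyloxy)-4-methyl-1-{(1R)-1-methyl-3-[(2S)-4-methyl-2-(triethylsilyloxy)pent-3-en-1-yl]-2-oxocyclohex-3-en-1-yl}hept-4-en-1-yl methanesulfonate
Conditions: MsCl, Et3N, CH2Cl2, 0 °C
Reagents that add atoms: methanesulfonyl chloride, CS(=O)(=O)Cl
Why: Mesylation through sulfene works on hindered secondary alcohols, and the quaternary C6 rules out β-elimination toward the ketone.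

Step 14
Reactants: 23 (1S,4E)-7-(tert-butyldiphenylsilyloxy)-4-methyl-1-{(1R)-1-methyl-3-[(2S)-4-methyl-2-(triethylsilyloxy)pent-3-en-1-yl]-2-oxocyclohex-3-en-1-yl}hept-4-en-1-yl methanesulfonate
Product: 24 (1S,4E)-7-(tert-butyldiphenylsilyloxy)-1-{(1R)-3-[(2S)-2-hydroxy-4-methylpent-3-en-1-yl]-1-methyl-2-oxocyclohex-3-en-1-yl}-4-methylhept-4-en-1-yl methanesulfonate
Conditions: HF·pyridine, pyridine, THF, 0 °C
Reagents that add atoms: none
Why: Buffered HF·pyridine removes the secondary triethylsilyl ether selectively while the primary TBDPS ether and the neopentyl-type mesylate persist.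

Step 15
Reactants: 24 (1S,4E)-7-(tert-butyldiphenylsilyloxy)-1-{(1R)-3-[(2S)-2-hydroxy-4-methylpent-3-en-1-yl]-1-methyl-2-oxocyclohex-3-en-1-yl}-4-methylhept-4-en-1-yl methanesulfonate
Product: 26 (3Z,5S)-3-[(4E,8E)-11-(tert-butyldiphenylsilyloxy)-4,8-dimethylundeca-4,8-dien-1-ylidene]-5-(2-methylprop-1-en-1-yl)dihydrofuran-2(3H)-one, via bicyclic hemiketal alkoxide 25 (not isolated)
Conditions: KHMDS (1.05 equiv), THF, −78 to 0 °C
Reagents that add atoms: none
Why: Proposed new method: deprotonation gives the side-chain alkoxide, which adds to the ring ketone to form hemiketal alkoxide 25; its oxyanion then expels the C1–C6 bond held anti-periplanar to the C7–OMs bond in a concerted Grob fragmentation, so the lactone carbonyl and the C6=C7 alkene form together and the γ-lactone remains closed. The closest known reaction is the intermolecular alkoxide-induced Grob fragmentation of cyclic β-sulfonyloxy ketones to alkenyl esters; a tethered alkoxide on a 2-substituted enone is the untested part. The lactone ring closes by 5-exo-trig attack of oxygen on the carbonyl carbon, preferred over 5-endo-trig conjugate addition at C3. No stereocentre is created: the carbinol centre is carried over unchanged and the hemiketal carbon is transient. The Z-alkylidene geometry follows from the carbonyl and C4 both having been ring members, and the E alkene from the (6R,7S)/(6S,7R) relationship read out through the anti-periplanar transition state. Enolisation and β-elimination toward C6 cannot compete because C6 is quaternary.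

Step 16
Reactants: 26 (3Z,5S)-3-[(4E,8E)-11-(tert-butyldiphenylsilyloxy)-4,8-dimethylundeca-4,8-dien-1-ylidene]-5-(2-methylprop-1-en-1-yl)dihydrofuran-2(3H)-one
Product: 27 (3Z,5S)-3-[(4E,8E)-11-hydroxy-4,8-dimethylundeca-4,8-dien-1-ylidene]-5-(2-methylprop-1-en-1-yl)dihydrofuran-2(3H)-one
Conditions: TBAF, AcOH, THF, rt
Reagents that add atoms: none
Why: Fluoride cleavage of the TBDPS ether, buffered with acetic acid so that the base-sensitive alkylidene lactone is neither isomerised nor opened.

Step 17
Reactants: 27 (3Z,5S)-3-[(4E,8E)-11-hydroxy-4,8-dimethylundeca-4,8-dien-1-ylidene]-5-(2-methylprop-1-en-1-yl)dihydrofuran-2(3H)-one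
Product: 28 (4E,8E)-4,8-dimethyl-11-[(3Z,5S)-5-(2-methylprop-1-en-1-yl)-2-oxodihydrofuran-3(2H)-ylidene]undeca-4,8-dienal
Conditions: Dess–Martin periodinane, NaHCO3, CH2Cl2, 0 °C
Reagents that add atoms: none
Why: Buffered Dess–Martin oxidation gives the β,γ-unsaturated aldehyde without migration of the trisubstituted alkene into conjugation; the crude aldehyde is used at once.

Step 18
Reactants: 28 (4E,8E)-4,8-dimethyl-11-[(3Z,5S)-5-(2-methylprop-1-en-1-yl)-2-oxodihydrofuran-3(2H)-ylidene]undeca-4,8-dienal; 29 4-bromofuran-2(5H)-one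
Product: 31 (3Z,5S)-3-[(4E,8E,11R)-11-hydroxy-4,8-dimethyl-11-(5-oxo-2,5-dihydrofuran-3-yl)undeca-4,8-dien-1-ylidene]-5-(2-methylprop-1-en-1-yl)dihydrofuran-2(3H)-one, via furanonylchromium dichloride 30 (not isolated)
Conditions: CrCl2, NiCl2 (cat.), enantiomeric oxazoline–sulfonamide ligand, Et3N, THF, rt
Reagents that add atoms: none
Why: Nozaki–Hiyama–Kishi reaction of a β-bromo-α,β-unsaturated lactone: the furanonylchromium(III) species adds only to the aldehyde (both lactones and all alkenes are spectators), and the enantiomeric ligand directs Si-face addition to give the (R)-carbinol.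

**Compound list**

1 | 6-methylcyclohex-2-en-1-one (racemic) | CC1CCC=CC1=O | starting material
2 | 2-iodo-6-methylcyclohex-2-en-1-one | CC1CCC=C(I)C1=O | intermediate
3 | allyltributylstannane | C=CC[Sn](CCCC)(CCCC)CCCC | starting material
4 | 2-allyl-6-methylcyclohex-2-en-1-one | C=CCC1=CCCC(C)C1=O | intermediate
5 | 2-(2,3-dihydroxypropyl)-6-methylcyclohex-2-en-1-one | OCC(O)CC1=CCCC(C)C1=O | intermediate
6 | 2-(5-methyl-6-oxocyclohex-1-en-1-yl)acetaldehyde | O=CCC1=CCCC(C)C1=O | intermediate
7 | 1-bromo-2-methylprop-1-ene | CC(C)=CBr | starting material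
8 | (2-methylprop-1-en-1-yl)chromium(III) dichloride | CC(C)=C[Cr](Cl)Cl | intermediate
9 | 2-[(2S)-2-hydroxy-4-methylpent-3-en-1-yl]-6-methylcyclohex-2-en-1-one (both C6 epimers) | CC(C)=C[C@@H](O)CC1=CCCC(C)C1=O | intermediate
10 | 6-methyl-2-[(2S)-4-methyl-2-(triethylsilyloxy)pent-3-en-1-yl]cyclohex-2-en-1-one (both C6 epimers) | CC(C)=C[C@@H](O[Si](CC)(CC)CC)CC1=CCCC(C)C1=O | intermediate
11 | lithium dienolate of 10 (lithium 2-methyl-6-[(2S)-4-methyl-2-(triethylsilyloxy)pent-3-en-1-yl]cyclohexa-1,5-dien-1-olate) | CC(C)=C[C@@H](O[Si](CC)(CC)CC)CC1=CCCC(C)=C1O[Li] | intermediate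
12 | 6-(hydroxymethyl)-6-methyl-2-[(2S)-4-methyl-2-(triethylsilyloxy)pent-3-en-1-yl]cyclohex-2-en-1-one (both C6 epimers) | CC(C)=C[C@@H](O[Si](CC)(CC)CC)CC1=CCCC(C)(CO)C1=O | intermediate
13 | 1-methyl-3-[(2S)-4-methyl-2-(triethylsilyloxy)pent-3-en-1-yl]-2-oxocyclohex-3-ene-1-carbaldehyde (both C1 epimers) | CC(C)=C[C@@H](O[Si](CC)(CC)CC)CC1=CCCC(C)(C=O)C1=O | intermediate
14 | tert-butyl(but-3-yn-1-yloxy)dimethylsilane | C#CCCO[Si](C)(C)C(C)(C)C | starting material
15 | [(1E)-4-(tert-butyldimethylsilyloxy)-2-methylbut-1-en-1-yl]dimethylalane | C[Al](C)/C=C(C)/CCO[Si](C)(C)C(C)(C)C | intermediate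
16 | lithium butyl[(1E)-4-(tert-butyldimethylsilyloxy)-2-methylbut-1-en-1-yl]dimethylaluminate | [Li+].CCCC[Al-](C)(C)/C=C(C)/CCO[Si](C)(C)C(C)(C)C | intermediate
17 | (3E)-6-[(tert-butyldimethylsilyl)oxy]-4-methylhex-3-en-1-ol | OCC/C=C(C)/CCO[Si](C)(C)C(C)(C)C | intermediate
18 | (3E)-1-[(tert-butyldimethylsilyl)oxy]-6-[(tert-butyldiphenylsilyl)oxy]-3-methylhex-3-ene | CC(C)(C)[Si](C)(C)OCC/C(C)=C/CCO[Si](c1ccccc1)(c1ccccc1)C(C)(C)C | intermediate
19 | (3E)-6-[(tert-butyldiphenylsilyl)oxy]-3-methylhex-3-en-1-ol | OCC/C(C)=C/CCO[Si](c1ccccc1)(c1ccccc1)C(C)(C)C | intermediate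
20 | {[(3E)-6-bromo-4-methylhex-3-en-1-yl]oxy}(tert-butyl)diphenylsilane | BrCC/C(C)=C/CCO[Si](c1ccccc1)(c1ccccc1)C(C)(C)C | intermediate
21 | [(3E)-6-(tert-butyldiphenylsilyloxy)-3-methylhex-3-en-1-yl]magnesium bromide | Br[Mg]CC/C(C)=C/CCO[Si](c1ccccc1)(c1ccccc1)C(C)(C)C | intermediate
22 | (6R)-6-[(1S,4E)-7-(tert-butyldiphenylsilyloxy)-1-hydroxy-4-methylhept-4-en-1-yl]-6-methyl-2-[(2S)-4-methyl-2-(triethylsilyloxy)pent-3-en-1-yl]cyclohex-2-en-1-one (accompanied by the (6S,1′R) isomer) | CC(C)=C[C@@H](O[Si](CC)(CC)CC)CC1=CCC[C@](C)([C@@H](O)CC/C(C)=C/CCO[Si](c2ccccc2)(c2ccccc2)C(C)(C)C)C1=O | intermediate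
23 | C7 mesylate of 22, triethylsilyl ether retained (accompanied by the (6S,7R) isomer) | CC(C)=C[C@@H](O[Si](CC)(CC)CC)CC1=CCC[C@](C)([C@@H](OS(C)(=O)=O)CC/C(C)=C/CCO[Si](c2ccccc2)(c2ccccc2)C(C)(C)C)C1=O | intermediate
24 | hydroxy mesylate, key-step precursor: (6R,7S)-2,6,6-trisubstituted cyclohex-2-enone with free (S)-carbinol (accompanied by the (6S,7R) isomer) | CC(C)=C[C@@H](O)CC1=CCC[C@](C)([C@@H](OS(C)(=O)=O)CC/C(C)=C/CCO[Si](c2ccccc2)(c2ccccc2)C(C)(C)C)C1=O | intermediate
25 | potassium 2,3,5,6,7,7a-hexahydro-1-benzofuran-7a-olate formed by addition of the carbinol oxygen of 24 to C1 (hemiketal carbon as both epimers) | CC(C)=C[C@@H]1CC2=CCC[C@](C)([C@@H](OS(C)(=O)=O)CC/C(C)=C/CCO[Si](c3ccccc3)(c3ccccc3)C(C)(C)C)C2([O-])O1.[K+] | intermediate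
26 | (3Z,5S)-3-[(4E,8E)-11-(tert-butyldiphenylsilyloxy)-4,8-dimethylundeca-4,8-dien-1-ylidene]-5-(2-methylprop-1-en-1-yl)dihydrofuran-2(3H)-one | CC(C)=C[C@@H]1C/C(=C/CC/C(C)=C/CC/C(C)=C/CCO[Si](c2ccccc2)(c2ccccc2)C(C)(C)C)C(=O)O1 | intermediate
27 | (3Z,5S)-3-[(4E,8E)-11-hydroxy-4,8-dimethylundeca-4,8-dien-1-ylidene]-5-(2-methylprop-1-en-1-yl)dihydrofuran-2(3H)-one | CC(C)=C[C@@H]1C/C(=C/CC/C(C)=C/CC/C(C)=C/CCO)C(=O)O1 | intermediate
28 | (4E,8E)-4,8-dimethyl-11-[(3Z,5S)-5-(2-methylprop-1-en-1-yl)-2-oxodihydrofuran-3(2H)-ylidene]undeca-4,8-dienal | CC(C)=C[C@@H]1C/C(=C/CC/C(C)=C/CC/C(C)=C/CC=O)C(=O)O1 | intermediate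
29 | 4-bromofuran-2(5H)-one | BrC1=CC(=O)OC1 | starting material
30 | (5-oxo-2,5-dihydrofuran-3-yl)chromium(III) dichloride | Cl[Cr](Cl)C1=CC(=O)OC1 | intermediate
31 | (3Z,5S)-3-[(4E,8E,11R)-11-hydroxy-4,8-dimethyl-11-(5-oxo-2,5-dihydrofuran-3-yl)undeca-4,8-dien-1-ylidene]-5-(2-methylprop-1-en-1-yl)dihydrofuran-2(3H)-one | CC(C)=C[C@@H]1C/C(=C/CC/C(C)=C/CC/C(C)=C/C[C@@H](O)C2=CC(=O)OC2)C(=O)O1 | target

**Totals**

Total step count: 18. Longest linear sequence: 14 steps (steps 1–7 and 12–18); steps 8–11 build the chain bromide.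

**Steps most likely to fail**

1. Step 15 (key step). The tethered alkoxide may fail to add to the hindered, conjugated carbonyl, or may act as a base so that elimination of the mesylate toward C8 or decomposition outruns fragmentation. The fallback sets out from mesylate 23 and uses the known intermolecular variant. Sodium methoxide in MeOH/THF at 0 °C to rt should add to the ketone and trigger the same anti-periplanar fragmentation, giving methyl (2Z,6E,10E)-13-(tert-butyldiphenylsilyloxy)-6,10-dimethyl-2-[(2S)-4-methyl-2-(triethylsilyloxy)pent-3-en-1-yl]trideca-2,6,10-trienoate F1. PPTS in MeOH then removes the triethylsilyl group to give the hydroxy ester F2. Warming F2 with catalytic CSA in toluene should close the γ-lactone and return to 26.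

2. Step 12. Chelation may be incomplete, giving poor facial selectivity at the formyl group (the C7 epimers would fragment to the Z isomer), and the hindered aldehyde may be reduced by β-hydride transfer from the Grignard reagent. The fallback sets out from ketone 10 and bromide 20 and forms the C6–C7 bond instead of C7–C8. Ketone 10 is converted with LDA and TMSCl into the trimethylsilyl dienol ether F3. Grignard reagent 21, made from 20, is formylated with DMF (Bouveault aldehyde synthesis) to (4E)-7-(tert-butyldiphenylsilyloxy)-4-methylhept-4-enal F4. A fluoride-catalysed aldol addition of F3 to F4 (TBAT cat., THF, −78 °C) runs through an open transition state, which is known to favour the ring-CH2/oxygen syn relationship with cyclic enol silanes; it should give the O-trimethylsilyl aldol F5. K2CO3 in MeOH at 0 °C frees the C7 hydroxyl and returns to 22 after chromatographic removal of any C7 epimer.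

3. Step 18. Enantiofacial control by the chiral chromium complex may be low, oxidative addition of the bromofuranone may be slow, and the β,γ-unsaturated aldehyde may isomerise while it waits. The fallback sets out from aldehyde 28 and moves stereocontrol to a reagent-controlled reduction. Ligand-free coupling of 28 with 29 (CrCl2, NiCl2 cat., DMF) should give 31 together with its (11S)-carbinol epimer F6. Buffered Dess–Martin oxidation of the mixture gives the 4-acylfuranone F7. Corey–Bakshi–Shibata reduction of F7 ((S)-methyl oxazaborolidine, catecholborane, toluene, −78 °C), with the furanone as the large group, should deliver the (R)-carbinol and so return to 31.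

**Further compounds**

F1 | step 15 | methyl (2Z,6E,10E)-13-(tert-butyldiphenylsilyloxy)-6,10-dimethyl-2-[(2S)-4-methyl-2-(triethylsilyloxy)pent-3-en-1-yl]trideca-2,6,10-trienoate | CC(C)=C[C@@H](O[Si](CC)(CC)CC)C/C(=C/CC/C(C)=C/CC/C(C)=C/CCO[Si](c1ccccc1)(c1ccccc1)C(C)(C)C)C(=O)OC
F2 | step 15 | methyl (2Z,6E,10E)-13-(tert-butyldiphenylsilyloxy)-2-[(2S)-2-hydroxy-4-methylpent-3-en-1-yl]-6,10-dimethyltrideca-2,6,10-trienoate | CC(C)=C[C@@H](O)C/C(=C/CC/C(C)=C/CC/C(C)=C/CCO[Si](c1ccccc1)(c1ccccc1)C(C)(C)C)C(=O)OC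
F3 | step 12 | triethyl{[(2S)-4-methyl-1-[5-methyl-6-(trimethylsilyloxy)cyclohexa-1,5-dien-1-yl]pent-3-en-2-yl]oxy}silane | CC(C)=C[C@@H](O[Si](CC)(CC)CC)CC1=CCCC(C)=C1O[Si](C)(C)C
F4 | step 12 | (4E)-7-(tert-butyldiphenylsilyloxy)-4-methylhept-4-enal | O=CCC/C(C)=C/CCO[Si](c1ccccc1)(c1ccccc1)C(C)(C)C
F5 | step 12 | O-trimethylsilyl ether of 22 at C7 | CC(C)=C[C@@H](O[Si](CC)(CC)CC)CC1=CCC[C@](C)([C@@H](O[Si](C)(C)C)CC/C(C)=C/CCO[Si](c2ccccc2)(c2ccccc2)C(C)(C)C)C1=O
F6 | step 18 | (11S)-carbinol epimer of 31 | CC(C)=C[C@@H]1C/C(=C/CC/C(C)=C/CC/C(C)=C/C[C@H](O)C2=CC(=O)OC2)C(=O)O1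
F7 | step 18 | (3Z,5S)-3-[(4E,8E)-4,8-dimethyl-11-oxo-11-(5-oxo-2,5-dihydrofuran-3-yl)undeca-4,8-dien-1-ylidene]-5-(2-methylprop-1-en-1-yl)dihydrofuran-2(3H)-one | CC(C)=C[C@@H]1C/C(=C/CC/C(C)=C/CC/C(C)=C/CC(=O)C2=CC(=O)OC2)C(=O)O1
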